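Minutes are the unit of this flask: in semi-batch dosing, the starting complex enters the incoming ligand at a steady rate over 60 min, and I want the amount standing at four times.

| flask | starting complex | incoming ligand | remark | time |
|---|---|---|---|---|
| eta | 0.12 M (fed, over 1.0 h) | 0.72 M | run made earlier |  |
| beta | 0.48 M (fed, over 1.0 h) | 0.72 M | run made earlier |  |
| zeta | 0.24 M (fed, over 1.0 h) | 1.1 M | run made earlier |  |
| flask | 0.24 M (fed, over 1.0 h) | 0.720 M |  | 1.0 h |

| run | time / min | starting complex / % | complex with two exchanged / % |
|---|---|---|---|
| eta | 2.50 | 2 | 0 |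
| eta | 8.00 | 10 | 0 |
| eta | 15.0 | 22 | 3 |
| eta | 20.0 | 31 | 0 |
| eta | 30.0 | 41 | 0 |
| eta | 40.0 | 58 | 0 |
| eta | 50.0 | 68 | 0 |
| beta | 2.50 | 5 | 2 |
| beta | 8.00 | 13 | 0 |
| beta | 15.0 | 21 | 0 |
| beta | 20.0 | 30 | 1 |
| beta | 30.0 | 44 | 0 |
| beta | 40.0 | 60 | 0 |
| beta | 50.0 | 69 | 0 |
| zeta | 4.00 | 7 | 0 |
| zeta | 12.0 | 17 | 0 |
| zeta | 20.0 | 30 | 1 |
| zeta | 30.0 | 47 | 0 |
| zeta | 50.0 | 70 | 0 |

(readings scatter by 1.5 percentage points)

- the analysis behind the earlier runs scatters by 1.5 percentage points, standard deviation
- steps thought possible: starting complex + incoming ligand <-> leaving ligand + complex with one exchanged; complex with one exchanged + incoming ligand <-> leaving ligand + complex with two exchanged; leaving ligand -> by-product carried off; 2 incoming ligand -> homo dimer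
- percentages count the whole charge, also what has not yet gone in

- amount of starting complex in percent of the starting complex charged, at 6.0 min, 20 min, 40 min and 1.0 h

I describe the loss of starting complex by an apparent lifetime τ, the mean time a dosed portion survives. The average portion has stood for half the elapsed time t, so the lost share of what has gone in is about t divided by 2τ, provided t is short against τ. At 50.0 min the beta run shows 69% against 83.3% fed, which I read as an apparent lifetime τ = 145 min, a reading that carries the scatter of the analysis. The eta run reads 68% at that time, although it carries 0.12 M of starting complex against 0.48 M in beta. This flask, at 0.24 M and 0.720 M of incoming ligand, lies between those two runs at their ligand level, so I carry τ over to it. My reckoning gives 57.5% at 40 min and 79.4% at 1.0 h.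

The forecast gives 9.8%, 31%, 58.5% and 81%, on the ground that “The eta and beta runs coincide despite a fourfold change in complex concentration”. Its value at 1.0 h stands above mine.

The flask gives 9.41%, 29.3%, 56.5% and 83.5%, and the forecast held.

    starting complex + incoming ligand ⇌ leaving ligand + complex with one exchanged (K = 3.20, k = 0.0380 L mol⁻¹ min⁻¹)
    complex with one exchanged + incoming ligand ⇌ leaving ligand + complex with two exchanged (K = 0.270, k = 0.00130 L mol⁻¹ min⁻¹)
    leaving ligand → by-product carried off (k = 0.270 min⁻¹)
    2 incoming ligand → homo dimer (k = 0.0600 L mol⁻¹ min⁻¹)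

At 1.0 h this flask keeps 14% of its incoming ligand unbound, less than the 83% of its starting complex. The same rule applied to the flask's value at 1.0 h gives an apparent lifetime of 182 min, longer than the τ of 145 min read from beta. On the zeta run, at 1.1 M of incoming ligand, τ gives 44.8% at 30.0 min, where the reading is 47%.

The numbers in the tables are calculated on assumed constants, noise included.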